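Retrosynthesis: the enol ether C=C is traced back to its 3,6-dihydropyran isomer and the γ-lactone is opened at C12–O(C8). The pyran is then cut at C11–C13 by a retro-[3,3] shift to a 6-vinyl-1,4-dioxan-2-one, which is cut at the ester C12–O(C11′) and ether C11–O(C12′) bonds into a decalin lactone and an elemane vinyl diol.
Feature used: spiro C11 carries the pyran oxygen, carboxyl C12 and ring CH2 C13, so the pyran is a dihydropyran-2-carboxylate. That is the product type of an ester-enolate Claisen shift of an allyl α-alkoxy ester held in a six-membered dioxanone ring.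
Elemane half, forward: the carvone ring is kept, isopropenyl (conjugate addition) and vinyl (aldol, elimination) are added, the ring carbonyl is removed, and the old isopropenyl carbon is rebuilt as the tertiary vinyl carbinol diol.
Decalin half, forward: ring B is annulated onto 2,6-dimethylcyclohexanone, C7 and C8 are functionalised through a dienyl triflate, and the cis γ-lactone is closed and converted to its α-diazo derivative.
Union: O–H insertion joins the halves, the γ-lactone is exchanged for the dioxanone, the Ireland–Claisen shift closes the pyran, then the γ-lactone is re-closed and the ring alkene is moved next to oxygen.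
Stereochemistry: the elemane centres come from carvone C5 (anti cuprate addition, anti aldol, final epimerisation); C11′ comes from a tartrate-controlled epoxidation and is relayed to C11 by the cyclic [3,3] shift; C10 comes from a chiral-imine Michael addition, and C4, C7 and C8 from reagent approach anti to the angular methyl.

Key step: step 25

Remark: decalin carbons carry eudesmane locants (ring C1–C10, C14 = 10-methyl, C15 = 4-methyl, side chain C11/C12; β = face of C14), elemane carbons are primed, El stands for (1S,3R,4R)-4-ethenyl-4-methyl-3-(prop-1-en-2-yl)cyclohexyl, and the imine Michael addition of step 12 is assumed to follow the facial sense known for the 2-methylcyclohexanone imine of the same amine.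

Step 1
Reactants: 1 (S)-(+)-carvone
Product: 2 (5S)-5-acetyl-2-methylcyclohex-2-en-1-one
Conditions: O3 (1 equiv), CH2Cl2/MeOH, −78 °C; Me2S, −78 °C to rt
Reagents that add atoms: ozone, [O-][O+]=O
Why: Ozone attacks the electron-rich 1,1-disubstituted alkene much faster than the electron-poor enone alkene, so ozonolysis with reductive work-up should cleave only the isopropenyl group and leave C5 untouched.

Step 2
Reactants: 2 (5S)-5-acetyl-2-methylcyclohex-2-en-1-one
Product: 3 (5S)-2-methyl-5-(2-methyl-1,3-dioxolan-2-yl)cyclohex-2-en-1-one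
Conditions: (Me3SiOCH2)2, Me3SiOTf (5 mol %), CH2Cl2, −78 °C
Reagents that add atoms: 1,2-bis(trimethylsilyloxy)ethane, C[Si](C)(C)OCCO[Si](C)(C)C
Why: Silyl-transfer ketalisation converts a saturated ketone far faster than an enone and, at −78 °C, should not enolise the adjacent C5 stereocentre (chemoselective dioxolane formation).

Step 3
Reactants: 3 (5S)-2-methyl-5-(2-methyl-1,3-dioxolan-2-yl)cyclohex-2-en-1-one; 4 isopropenylmagnesium bromide
Product: 6 (2S,3R,5S)-2-[1-hydroxy-2-(phenylselanyl)ethyl]-2-methyl-5-(2-methyl-1,3-dioxolan-2-yl)-3-(prop-1-en-2-yl)cyclohexan-1-one (carbinol epimers), via magnesium enolate 5 (not isolated)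
Conditions: CuBr·SMe2 (10 mol %), THF, −78 to −40 °C; then PhSeCH2CHO, −78 °C; aq NH4Cl
Reagents that add atoms: (phenylselanyl)acetaldehyde, O=CC[Se]c1ccccc1
Why: Copper-catalysed conjugate addition delivers the isopropenyl group to C3 by axial attack anti to the C5 substituent, and the magnesium enolate then adds to the aldehyde at C2 on the face away from the new C3 group, which fixes the quaternary centre (tandem conjugate addition–aldol reaction).

Step 4
Reactants: 6 (2S,3R,5S)-2-[1-hydroxy-2-(phenylselanyl)ethyl]-2-methyl-5-(2-methyl-1,3-dioxolan-2-yl)-3-(prop-1-en-2-yl)cyclohexan-1-one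
Product: 7 (2R,3R,5S)-2-ethenyl-2-methyl-5-(2-methyl-1,3-dioxolan-2-yl)-3-(prop-1-en-2-yl)cyclohexan-1-one
Conditions: MeSO2Cl, Et3N, CH2Cl2, 0 °C to rt
Reagents that add atoms: none
Why: Mesylation of a β-hydroxy selenide triggers anti elimination of the oxygen and selenium groups, a regiospecific olefin-forming elimination that can only give the terminal vinyl group.

Step 5
Reactants: 7 (2R,3R,5S)-2-ethenyl-2-methyl-5-(2-methyl-1,3-dioxolan-2-yl)-3-(prop-1-en-2-yl)cyclohexan-1-one
Product: 9 2-[(1R,3R,4R)-4-ethenyl-4-methyl-3-(prop-1-en-2-yl)cyclohexyl]-2-methyl-1,3-dioxolane, via hydrazone 8 (not isolated)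
Conditions: N2H4·H2O, KOH, diethylene glycol, 130 °C then 200 °C
Reagents that add atoms: none
Why: Wolff–Kishner reduction removes the ring carbonyl through hydrazone 8 without touching the ketal or the alkenes, and no stereocentre is at risk because the ketone lies between a quaternary carbon and a methylene group.

Step 6
Reactants: 9 2-[(1R,3R,4R)-4-ethenyl-4-methyl-3-(prop-1-en-2-yl)cyclohexyl]-2-methyl-1,3-dioxolane
Product: 11 El–C(O)CH3 (1-[(1S,3R,4R)-4-ethenyl-4-methyl-3-(prop-1-en-2-yl)cyclohexyl]ethan-1-one), via C1-epimeric ketone 10 (not isolated)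
Conditions: 1 M HCl, THF, rt; then NaOMe, MeOH, rt
Reagents that add atoms: water, O
Why: Acid-catalysed ketal hydrolysis frees the methyl ketone, and methoxide-mediated enolisation should then equilibrate the acetyl-bearing carbon to the diastereomer with acetyl and isopropenyl both equatorial (cis), a thermodynamic epimerisation that corrects the relative configuration left by the anti conjugate addition.

Step 7
Reactants: 11 El–C(O)CH3
Product: 12 2-methyl-2-El-oxirane (both epimers at the oxirane carbon)
Conditions: Me3SI, n-BuLi, THF, −10 °C to rt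
Reagents that add atoms: trimethylsulfonium iodide, C[S+](C)C.[I-]
Why: Corey–Chaykovsky epoxidation, in which the sulfonium ylide adds to the ketone and closes the oxirane; the new centre is inconsequential because it becomes sp2 in step 8.

Step 8
Reactants: 12 2-methyl-2-El-oxirane
Product: 13 2-El-prop-2-en-1-ol
Conditions: LiNEt2 (from Et2NH, n-BuLi), Et2O/hexane, reflux
Reagents that add atoms: none
Why: Lithium amide-induced isomerisation of an epoxide to an allylic alcohol proceeds by syn β-elimination with removal of the least hindered proton, here from the methyl group, which should give the 2-substituted allyl alcohol.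

Step 9
Reactants: 13 2-El-prop-2-en-1-ol
Product: 14 [(2R)-2-El-oxiran-2-yl]methanol
Conditions: Ti(Oi-Pr)4 (10 mol %), D-(−)-diisopropyl tartrate (12 mol %), t-BuOOH, 4 Å sieves, CH2Cl2, −20 °C
Reagents that add atoms: tert-butyl hydroperoxide, CC(C)(C)OO
Why: Sharpless asymmetric epoxidation acts only on the allylic alcohol alkene, and the D-(−)-tartrate ligand should deliver oxygen to the face that gives the (2R)-oxirane, so C11′ is set by the reagent and not by the distant ring centres.

Step 10
Reactants: 14 [(2R)-2-El-oxiran-2-yl]methanol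
Product: 15 tert-butyl{[(2S)-2-El-oxiran-2-yl]methoxy}dimethylsilane
Conditions: t-BuMe2SiCl, imidazole, DMF, 0 °C to rt
Reagents that add atoms: tert-butyldimethylsilyl chloride, CC(C)(C)[Si](C)(C)Cl
Why: Silylation of the primary alcohol prevents alkoxide formation and thus the Payne-type epoxide migration that would scramble C11′ under the basic conditions of step 11 (silyl ether protection; the descriptor changes by priority only).

Step 11
Reactants: 15 tert-butyl{[(2S)-2-El-oxiran-2-yl]methoxy}dimethylsilane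
Product: 17 (2R)-2-El-but-3-ene-1,2-diol, via carbinol silyl ether 16 (not isolated)
Conditions: Me3SI, n-BuLi, THF, −10 °C to rt; then Bu4NF, THF, rt
Reagents that add atoms: trimethylsulfonium iodide, C[S+](C)C.[I-]
Why: Dimethylsulfonium methylide opens the oxirane at its CH2 group and the β-alkoxy sulfonium salt loses dimethyl sulfide, a one-carbon homologation of an epoxide to an allylic alcohol in which no bond to C11′ is broken, so its configuration is kept; fluoride then cleaves the silyl ether.

Step 12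
Reactants: 18 2,6-dimethylcyclohexan-1-one; 19 methyl vinyl ketone
Product: 22 (2R)-2,6-dimethyl-2-(3-oxobutyl)cyclohexan-1-one (C6 epimers), via chiral imine 20 (not isolated), via Michael adduct imine 21 (not isolated)
Conditions: (S)-1-phenylethylamine, TsOH (cat.), toluene, reflux (−H2O); 19, THF, rt to 50 °C; 20% aq AcOH, rt
Reagents that add atoms: water, O
Why: The secondary enamine tautomer of the chiral imine adds to the enone at a substituted α-carbon on the face dictated by the phenylethyl group (deracemising Michael addition of a chiral imine), which sets C10; hydrolysis returns the ketone and the amine.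

Step 13
Reactants: 22 (2R)-2,6-dimethyl-2-(3-oxobutyl)cyclohexan-1-one
Product: 23 (4aR)-4a,8-dimethyl-4,4a,5,6,7,8-hexahydronaphthalen-2(3H)-one (C8 epimers)
Conditions: NaOMe, MeOH, rt to 60 °C
Reagents that add atoms: none
Why: Base-mediated intramolecular aldol condensation (second stage of a Robinson annulation) closes ring B as the conjugated enone; C4 is epimerisable here and is left undefined until step 15.

Step 14
Reactants: 23 (4aR)-4a,8-dimethyl-4,4a,5,6,7,8-hexahydronaphthalen-2(3H)-one
Product: 24 (4aR)-4a,8-dimethyl-4,4a,5,6-tetrahydronaphthalen-2(3H)-one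
Conditions: chloranil, t-BuOH, reflux
Reagents that add atoms: none
Why: Quinone dehydrogenation of a γ-methyl enone through its dienol gives the linear dienone, which removes the C4 epimer mixture by making C4 sp2.

Step 15
Reactants: 24 (4aR)-4a,8-dimethyl-4,4a,5,6-tetrahydronaphthalen-2(3H)-one
Product: 25 (4aR,8S)-4a,8-dimethyl-4,4a,5,6,7,8-hexahydronaphthalen-2(3H)-one (methyl groups cis)
Conditions: H2 (1 atm), 5% Pd/C, EtOAc, 0 °C, stopped after 1 equiv
Reagents that add atoms: none
Why: Catalytic hydrogenation of a linear dienone takes place at the remote γ,δ alkene, and hydrogen should be delivered to the face opposite the axial angular methyl group, placing H-4 α and the C4 methyl β as the kinetic product.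

Step 16
Reactants: 25 (4aR,8S)-4a,8-dimethyl-4,4a,5,6,7,8-hexahydronaphthalen-2(3H)-one
Product: 27 (4aR,8S)-4a,8-dimethyl-4,4a,5,6,7,8-hexahydronaphthalen-2-yl trifluoromethanesulfonate, via lithium dienolate 26 (not isolated)
Conditions: LiN(i-Pr)2, THF, −78 °C; PhNTf2, −78 to 0 °C
Reagents that add atoms: N-phenylbis(trifluoromethanesulfonimide), O=S(=O)(N(c1ccccc1)S(=O)(=O)C(F)(F)F)C(F)(F)F
Why: Kinetic deprotonation of the enone at the α′ carbon C8 gives the cross-conjugated dienolate, which is O-sulfonylated to the dienyl triflate (enol triflate formation) without touching C4.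

Step 17
Reactants: 27 (4aR,8S)-4a,8-dimethyl-4,4a,5,6,7,8-hexahydronaphthalen-2-yl trifluoromethanesulfonate
Product: 28 methyl 2-[(4aR,8S)-4a,8-dimethyl-4,4a,5,6,7,8-hexahydronaphthalen-2-yl]acetate
Conditions: BrZnCH2CO2Me (from BrCH2CO2Me, Zn), Pd(PPh3)4 (5 mol %), THF, 60 °C
Reagents that add atoms: methyl bromoacetate (used as its zinc reagent), COC(=O)CBr
Why: Negishi cross-coupling, in which oxidative addition of the dienyl triflate to zerovalent palladium, transmetalation with the zinc ester enolate (Reformatsky reagent) and reductive elimination should attach the acetate unit C11–C12 to C7.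

Step 18
Reactants: 28 methyl 2-[(4aR,8S)-4a,8-dimethyl-4,4a,5,6,7,8-hexahydronaphthalen-2-yl]acetate
Product: 30 methyl 8α-hydroxy-13-noreudesm-5-en-12-oate (H-7 α), via alkylborane 29 (not isolated)
Conditions: 9-BBN, THF, 50 °C; then 30% H2O2, aq NaOAc, 0 °C to rt
Reagents that add atoms: hydrogen peroxide, OO
Why: Hydroboration–oxidation, in which the dialkylborane adds to the less hindered C7=C8 bond with boron on C8, syn and from the α face away from the axial C14 methyl, which sets H-7 α and gives the 8α alcohol.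

Step 19
Reactants: 30 methyl 8α-hydroxy-13-noreudesm-5-en-12-oate
Product: 31 methyl 8-oxo-13-noreudesm-5-en-12-oate (H-7 α)
Conditions: Dess–Martin periodinane, NaHCO3, CH2Cl2, 0 °C to rt
Reagents that add atoms: none
Why: Dess–Martin oxidation converts the secondary alcohol into the ketone under buffered conditions that should neither move the β,γ alkene into conjugation nor epimerise the equatorial C7 side chain.

Step 20
Reactants: 31 methyl 8-oxo-13-noreudesm-5-en-12-oate
Product: 33 13-noreudesm-5-en-12,8β-olide (cis-fused γ-lactone), via hydroxy ester 32 (not isolated)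
Conditions: NaBH4, MeOH, −20 °C to rt
Reagents that add atoms: none
Why: Hydride reduction of the ketone should occur from the α face because axial approach is blocked by the syn-axial C14 methyl, giving the axial 8β alkoxide, which closes onto the cis ester to form the γ-lactone (reduction–lactonisation).

Step 21
Reactants: 33 13-noreudesm-5-en-12,8β-olide
Product: 35 11-diazo-13-noreudesm-5-en-12,8β-olide, via trifluoroacetyl lactone 34 (not isolated)
Conditions: LiN(SiMe3)2, THF, −78 °C; CF3CO2CH2CF3; then MeSO2N3, Et3N, MeCN, rt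
Reagents that add atoms: methanesulfonyl azide, CS(=O)(=O)N=[N+]=[N-]
Why: Deacylative diazo transfer, in which the lactone enolate is trifluoroacetylated and the activated intermediate takes the diazo group from the sulfonyl azide with loss of the trifluoroacetyl group.

Step 22
Reactants: 35 11-diazo-13-noreudesm-5-en-12,8β-olide; 17 (2R)-2-El-but-3-ene-1,2-diol
Product: 36 11-[(2R)-2-El-2-hydroxybut-3-enyloxy]-13-noreudesm-5-en-12,8β-olide (C11 epimers)
Conditions: Rh2(O2CCPh3)4 (2 mol %), CH2Cl2, −78 to −40 °C, 35 (2 equiv) added slowly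
Reagents that add atoms: none
Why: Rhodium carbenoid O–H insertion into the primary hydroxyl (less hindered than the tertiary carbinol) forms the C11–O ether bond; the bulky carboxylate ligands and low temperature are chosen to slow the competing 1,2-hydride shift of H-7, and the C11 configuration is irrelevant because it is erased in step 25.

Step 23
Reactants: 36 11-[(2R)-2-El-2-hydroxybut-3-enyloxy]-13-noreudesm-5-en-12,8β-olide
Product: 39 11-[(2R)-2-El-2-hydroxybut-3-enyloxy]-8β-(triethylsilyloxy)-13-noreudesm-5-en-12-oic acid, via lithium carboxylate 37 (not isolated), via bis-silyl compound 38 (not isolated)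
Conditions: LiOH, THF/H2O, rt; evaporate; Et3SiCl, imidazole, DMF, rt; aq NaHCO3
Reagents that add atoms: lithium hydroxide, [Li+].[OH-]; chlorotriethylsilane, CC[Si](CC)(CC)Cl
Why: Saponification opens the γ-lactone, and silylation with Et3SiCl–imidazole should take place at the secondary C8 hydroxyl and the carboxylate but not at the tertiary allylic carbinol, after which the labile silyl ester is hydrolysed on work-up (lactone hydrolysis and selective silyl protection).

Step 24
Reactants: 39 11-[(2R)-2-El-2-hydroxybut-3-enyloxy]-8β-(triethylsilyloxy)-13-noreudesm-5-en-12-oic acid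
Product: 41 (6R)-6-ethenyl-6-El-3-[8β-(triethylsilyloxy)-11,12,13-trinoreudesm-5-en-7β-yl]-1,4-dioxan-2-one (C3 epimers), via mixed anhydride 40 (not isolated)
Conditions: 2,4,6-Cl3C6H2COCl, Et3N, THF, rt; DMAP, toluene, 60 °C
Reagents that add atoms: none
Why: Yamaguchi lactonisation, in which the mixed anhydride acylates the only free hydroxyl, the tertiary C11′ carbinol, in a six-membered ring closure that forms the 1,4-dioxan-2-one.

Step 25
Reactants: 41 (6R)-6-ethenyl-6-El-3-[8β-(triethylsilyloxy)-11,12,13-trinoreudesm-5-en-7β-yl]-1,4-dioxan-2-one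
Product: 44 (2R)-5-El-2-[8β-(triethylsilyloxy)-11,12,13-trinoreudesm-5-en-7β-yl]-3,6-dihydro-2H-pyran-2-carboxylic acid, via silyl ketene acetal 42 (not isolated), via silyl ester 43 (not isolated)
Conditions: LiN(i-Pr)2, Me3SiCl/Et3N, THF, −78 °C to rt; toluene, 60 °C; aq citric acid
Reagents that add atoms: none
Why: Lithium diisopropylamide removes H-11 in the presence of Me3SiCl to give the silyl ketene acetal, whose C11=C12 geometry is fixed by the dioxanone ring, and on warming the axial vinyl group on C11′ bonds through its terminal carbon C13 to C11 while the C11′–O ester bond breaks, a [3,3]-sigmatropic (Ireland–Claisen) shift through a boat-like bicyclic transition state. The closest known reaction type is the enolate Claisen ring exchange of 6-alkenyl-1,4-dioxan-2-ones to 3,6-dihydro-2H-pyran-2-carboxylic acids, and the substrate belongs to that class, differing only in its crowding (tertiary C6, quaternary carbon formed). The dihydropyran is closed by this ring exchange, with C11–C13 formed across the 3- and 6-positions of the dioxanone, whose ether oxygen and C12′ become the pyran oxygen and C6. The one new stereocentre, quaternary C11, is controlled by C11′, because the tether lets C13 reach only the ketene acetal face on which the vinyl group stands, so the (6R) centre is relayed to (11R) while the earlier C11 mixture is erased. The step needs enolisation at C11 (the only C–H next to a carbonyl) and a suprafacial shift (enforced by the ring), and the bulky El group prefers the equatorial site on C11′, which leaves the vinyl group axial as required.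

Step 26
Reactants: 44 (2R)-5-El-2-[8β-(triethylsilyloxy)-11,12,13-trinoreudesm-5-en-7β-yl]-3,6-dihydro-2H-pyran-2-carboxylic acid
Product: 46 (11R)-13-noreudesm-5-en-12,8β-olide spiro-fused at C11 to C2 of 5-El-3,6-dihydro-2H-pyran, via hydroxy acid 45 (not isolated)
Conditions: HF·pyridine, THF, 0 °C to rt
Reagents that add atoms: none
Why: Fluoride-mediated desilylation frees the 8β hydroxyl, which lies cis to the carboxylic acid and should lactonise under the mildly acidic conditions (desilylation–lactonisation), closing the cis-fused γ-lactone without touching C11.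

Step 27
Reactants: 46 (11R)-13-noreudesm-5-en-12,8β-olide spiro-fused at C11 to C2 of 5-El-3,6-dihydro-2H-pyran
Product: 47 CNP0175206.1 (the 3,4-dihydro-2H-pyran isomer of 46 with the O–CH=C(El) enol ether)
Conditions: RuHCl(CO)(PPh3)3 (5 mol %), toluene, 80 °C
Reagents that add atoms: none
Why: Ruthenium hydride-catalysed alkene isomerisation (hydrometalation then β-hydride elimination) should move the pyran C=C bond from the allyl ether position into conjugation with oxygen, the thermodynamically favoured enol ether; no stereocentre is involved.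

Compound list
1 | (S)-(+)-carvone | CC1=CC[C@@H](CC1=O)C(=C)C | starting material
2 | (5S)-5-acetyl-2-methylcyclohex-2-en-1-one | CC1=CC[C@@H](CC1=O)C(C)=O | intermediate
3 | (5S)-2-methyl-5-(2-methyl-1,3-dioxolan-2-yl)cyclohex-2-en-1-one | CC1=CC[C@@H](CC1=O)C2(C)OCCO2 | intermediate
4 | isopropenylmagnesium bromide | CC(=C)[Mg]Br | starting material
5 | bromomagnesium (3R,5S)-2-methyl-5-(2-methyl-1,3-dioxolan-2-yl)-3-(prop-1-en-2-yl)cyclohex-1-en-1-olate | CC1=C(O[Mg]Br)C[C@@H](C2(C)OCCO2)C[C@@H]1C(C)=C | intermediate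
6 | (2S,3R,5S)-2-[1-hydroxy-2-(phenylselanyl)ethyl]-2-methyl-5-(2-methyl-1,3-dioxolan-2-yl)-3-(prop-1-en-2-yl)cyclohexan-1-one (carbinol epimers) | OC(C[Se]c1ccccc1)[C@@]1(C)C(=O)C[C@@H](C2(C)OCCO2)C[C@@H]1C(C)=C | intermediate
7 | (2R,3R,5S)-2-ethenyl-2-methyl-5-(2-methyl-1,3-dioxolan-2-yl)-3-(prop-1-en-2-yl)cyclohexan-1-one | C=C[C@@]1(C)C(=O)C[C@@H](C2(C)OCCO2)C[C@@H]1C(C)=C | intermediate
8 | hydrazone of 7 | C=C[C@@]1(C)C(=NN)C[C@@H](C2(C)OCCO2)C[C@@H]1C(C)=C | intermediate
9 | 2-[(1R,3R,4R)-4-ethenyl-4-methyl-3-(prop-1-en-2-yl)cyclohexyl]-2-methyl-1,3-dioxolane | C=C[C@@]1(C)CC[C@@H](C2(C)OCCO2)C[C@@H]1C(C)=C | intermediate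
10 | 1-[(1R,3R,4R)-4-ethenyl-4-methyl-3-(prop-1-en-2-yl)cyclohexyl]ethan-1-one (acetyl trans to isopropenyl) | C=C[C@@]1(C)CC[C@@H](C(C)=O)C[C@@H]1C(C)=C | intermediate
11 | El–C(O)CH3, 1-[(1S,3R,4R)-4-ethenyl-4-methyl-3-(prop-1-en-2-yl)cyclohexyl]ethan-1-one | C=C[C@@]1(C)CC[C@H](C(C)=O)C[C@@H]1C(C)=C | intermediate
12 | 2-methyl-2-El-oxirane (both epimers at the oxirane carbon) | C=C[C@@]1(C)CC[C@H](C2(C)CO2)C[C@@H]1C(C)=C | intermediate
13 | 2-El-prop-2-en-1-ol | C=C[C@@]1(C)CC[C@H](C(=C)CO)C[C@@H]1C(C)=C | intermediate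
14 | [(2R)-2-El-oxiran-2-yl]methanol | C=C[C@@]1(C)CC[C@H]([C@@]2(CO)CO2)C[C@@H]1C(C)=C | intermediate
15 | tert-butyl{[(2S)-2-El-oxiran-2-yl]methoxy}dimethylsilane | C=C[C@@]1(C)CC[C@H]([C@@]2(CO[Si](C)(C)C(C)(C)C)CO2)C[C@@H]1C(C)=C | intermediate
16 | (2R)-1-[tert-butyl(dimethyl)silyloxy]-2-El-but-3-en-2-ol | C=C[C@@]1(C)CC[C@H]([C@@](O)(CO[Si](C)(C)C(C)(C)C)C=C)C[C@@H]1C(C)=C | intermediate
17 | (2R)-2-El-but-3-ene-1,2-diol | C=C[C@@]1(C)CC[C@H]([C@@](O)(CO)C=C)C[C@@H]1C(C)=C | intermediate
18 | 2,6-dimethylcyclohexan-1-one (cis/trans mixture) | CC1CCCC(C)C1=O | starting material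
19 | methyl vinyl ketone (but-3-en-2-one) | CC(=O)C=C | starting material
20 | N-[(1S)-1-phenylethyl]-2,6-dimethylcyclohexan-1-imine | C[C@H](N=C1C(C)CCCC1C)c1ccccc1 | intermediate
21 | 4-[(1R)-1,3-dimethyl-2-{[(1S)-1-phenylethyl]imino}cyclohexyl]butan-2-one | C[C@H](N=C1C(C)CCC[C@]1(C)CCC(C)=O)c1ccccc1 | intermediate
22 | (2R)-2,6-dimethyl-2-(3-oxobutyl)cyclohexan-1-one (C6 epimers) | CC(=O)CC[C@@]1(C)CCCC(C)C1=O | intermediate
23 | (4aR)-4a,8-dimethyl-4,4a,5,6,7,8-hexahydronaphthalen-2(3H)-one (C8 epimers) | O=C1CC[C@@]2(C)CCCC(C)C2=C1 | intermediate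
24 | (4aR)-4a,8-dimethyl-4,4a,5,6-tetrahydronaphthalen-2(3H)-one | O=C1CC[C@@]2(C)CCC=C(C)C2=C1 | intermediate
25 | (4aR,8S)-4a,8-dimethyl-4,4a,5,6,7,8-hexahydronaphthalen-2(3H)-one (methyl groups cis) | O=C1CC[C@@]2(C)CCC[C@H](C)C2=C1 | intermediate
26 | lithium (4aR,8S)-4a,8-dimethyl-4,4a,5,6,7,8-hexahydronaphthalen-2-olate (cross-conjugated dienolate) | [Li]OC1=CC[C@@]2(C)CCC[C@H](C)C2=C1 | intermediate
27 | (4aR,8S)-4a,8-dimethyl-4,4a,5,6,7,8-hexahydronaphthalen-2-yl trifluoromethanesulfonate | O=S(=O)(OC1=CC[C@@]2(C)CCC[C@H](C)C2=C1)C(F)(F)F | intermediate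
28 | methyl 2-[(4aR,8S)-4a,8-dimethyl-4,4a,5,6,7,8-hexahydronaphthalen-2-yl]acetate | COC(=O)CC1=CC[C@@]2(C)CCC[C@H](C)C2=C1 | intermediate
29 | B-alkyl-9-borabicyclo[3.3.1]nonane from 28 (boron on C8 α, H-7 α) | COC(=O)C[C@@H]1[C@@H](B3C4CCCC3CCC4)C[C@@]2(C)CCC[C@H](C)C2=C1 | intermediate
30 | methyl 8α-hydroxy-13-noreudesm-5-en-12-oate (4β,10β-dimethyl, H-7 α) | COC(=O)C[C@@H]1[C@@H](O)C[C@@]2(C)CCC[C@H](C)C2=C1 | intermediate
31 | methyl 8-oxo-13-noreudesm-5-en-12-oate (H-7 α) | COC(=O)C[C@@H]1C(=O)C[C@@]2(C)CCC[C@H](C)C2=C1 | intermediate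
32 | methyl 8β-hydroxy-13-noreudesm-5-en-12-oate (H-7 α) | COC(=O)C[C@@H]1[C@H](O)C[C@@]2(C)CCC[C@H](C)C2=C1 | intermediate
33 | 13-noreudesm-5-en-12,8β-olide (cis-fused γ-lactone, H-7 α, H-8 α) | O=C1O[C@@H]2C[C@@]3(C)CCC[C@H](C)C3=C[C@@H]2C1 | intermediate
34 | 11-(trifluoroacetyl)-13-noreudesm-5-en-12,8β-olide | O=C1O[C@@H]2C[C@@]3(C)CCC[C@H](C)C3=C[C@@H]2C1C(=O)C(F)(F)F | intermediate
35 | 11-diazo-13-noreudesm-5-en-12,8β-olide | O=C1O[C@@H]2C[C@@]3(C)CCC[C@H](C)C3=C[C@@H]2C1=[N+]=[N-] | intermediate
36 | 11-[(2R)-2-El-2-hydroxybut-3-enyloxy]-13-noreudesm-5-en-12,8β-olide (C11 epimers) | C=C[C@@]1(C)CC[C@H]([C@@](O)(COC2C(=O)O[C@@H]3C[C@@]4(C)CCC[C@H](C)C4=C[C@@H]32)C=C)C[C@@H]1C(C)=C | intermediate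
37 | lithium 11-[(2R)-2-El-2-hydroxybut-3-enyloxy]-8β-hydroxy-13-noreudesm-5-en-12-oate | [Li+].C=C[C@@]1(C)CC[C@H]([C@@](O)(COC(C([O-])=O)[C@H]2C=C3[C@@H](C)CCC[C@]3(C)C[C@H]2O)C=C)C[C@@H]1C(C)=C | intermediate
38 | triethylsilyl 11-[(2R)-2-El-2-hydroxybut-3-enyloxy]-8β-(triethylsilyloxy)-13-noreudesm-5-en-12-oate | C=C[C@@]1(C)CC[C@H]([C@@](O)(COC(C(=O)O[Si](CC)(CC)CC)[C@H]2C=C3[C@@H](C)CCC[C@]3(C)C[C@H]2O[Si](CC)(CC)CC)C=C)C[C@@H]1C(C)=C | intermediate
39 | 11-[(2R)-2-El-2-hydroxybut-3-enyloxy]-8β-(triethylsilyloxy)-13-noreudesm-5-en-12-oic acid | C=C[C@@]1(C)CC[C@H]([C@@](O)(COC(C(=O)O)[C@H]2C=C3[C@@H](C)CCC[C@]3(C)C[C@H]2O[Si](CC)(CC)CC)C=C)C[C@@H]1C(C)=C | intermediate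
40 | mixed anhydride of 39 with 2,4,6-trichlorobenzoic acid | C=C[C@@]1(C)CC[C@H]([C@@](O)(COC(C(=O)OC(=O)c5c(Cl)cc(Cl)cc5Cl)[C@H]2C=C3[C@@H](C)CCC[C@]3(C)C[C@H]2O[Si](CC)(CC)CC)C=C)C[C@@H]1C(C)=C | intermediate
41 | (6R)-6-ethenyl-6-El-3-[8β-(triethylsilyloxy)-11,12,13-trinoreudesm-5-en-7β-yl]-1,4-dioxan-2-one (C3 epimers) | C=C[C@@]1(C)CC[C@H]([C@]2(C=C)COC([C@H]3C=C4[C@@H](C)CCC[C@]4(C)C[C@H]3O[Si](CC)(CC)CC)C(=O)O2)C[C@@H]1C(C)=C | intermediate
42 | (6R)-6-ethenyl-6-El-3-[8β-(triethylsilyloxy)-11,12,13-trinoreudesm-5-en-7β-yl]-2-(trimethylsilyloxy)-5,6-dihydro-1,4-dioxine | C=C[C@@]1(C)CC[C@H]([C@]2(C=C)COC([C@H]3C=C4[C@@H](C)CCC[C@]4(C)C[C@H]3O[Si](CC)(CC)CC)=C(O[Si](C)(C)C)O2)C[C@@H]1C(C)=C | intermediate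
43 | trimethylsilyl (2R)-5-El-2-[8β-(triethylsilyloxy)-11,12,13-trinoreudesm-5-en-7β-yl]-3,6-dihydro-2H-pyran-2-carboxylate | C=C[C@@]1(C)CC[C@H](C=2CO[C@@]([C@H]3C=C4[C@@H](C)CCC[C@]4(C)C[C@H]3O[Si](CC)(CC)CC)(CC=2)C(=O)O[Si](C)(C)C)C[C@@H]1C(C)=C | intermediate
44 | (2R)-5-El-2-[8β-(triethylsilyloxy)-11,12,13-trinoreudesm-5-en-7β-yl]-3,6-dihydro-2H-pyran-2-carboxylic acid | C=C[C@@]1(C)CC[C@H](C=2CO[C@@]([C@H]3C=C4[C@@H](C)CCC[C@]4(C)C[C@H]3O[Si](CC)(CC)CC)(CC=2)C(=O)O)C[C@@H]1C(C)=C | intermediate
45 | (2R)-5-El-2-[8β-hydroxy-11,12,13-trinoreudesm-5-en-7β-yl]-3,6-dihydro-2H-pyran-2-carboxylic acid | C=C[C@@]1(C)CC[C@H](C=2CO[C@@]([C@H]3C=C4[C@@H](C)CCC[C@]4(C)C[C@H]3O)(CC=2)C(=O)O)C[C@@H]1C(C)=C | intermediate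
46 | (11R)-13-noreudesm-5-en-12,8β-olide spiro-fused at C11 to C2 of 5-El-3,6-dihydro-2H-pyran | C=C[C@@]1(C)CC[C@H](C2=CC[C@]3(OC2)C(=O)O[C@@H]2C[C@@]4(C)CCC[C@H](C)C4=C[C@@H]23)C[C@@H]1C(C)=C | intermediate
47 | CNP0175206.1, (11R)-13-noreudesm-5-en-12,8β-olide spiro-fused at C11 to C2 of 5-El-3,4-dihydro-2H-pyran | C=C[C@@]1(C)CC[C@H](C2=CO[C@@]3(CC2)C(=O)O[C@@H]2C[C@@]4(C)CCC[C@H](C)C4=C[C@@H]23)C[C@@H]1C(=C)C | target

Total step count: 27.
Longest linear sequence: 17 steps (steps 1–11 and 22–27, from (S)-carvone). The decalin branch contributes steps 12–21 before the union.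

Steps most likely to fail

1. Step 22 (O–H insertion). The rhodium carbenoid may undergo 1,2-shift of H-7 to the conjugated butenolide faster than it is captured by the hindered, neopentyl-type primary hydroxyl, so the diazo lactone would be consumed without forming the ether. The fallback forms the ether by epoxide opening instead of carbene insertion and sets out from 13 and 33. Epoxidation of allylic alcohol 13 with Ti(Oi-Pr)4, L-(+)-diisopropyl tartrate and t-BuOOH would give [(2S)-2-El-oxiran-2-yl]methanol F1; the opposite tartrate is needed because in this sequence the hydroxymethyl arm, not the oxirane CH2, becomes the vinyl group. Oxidation with SO3·pyridine, DMSO and i-Pr2NEt would give (2R)-2-El-oxirane-2-carbaldehyde F2, and Ph3P=CH2 would give (2R)-2-ethenyl-2-El-oxirane F3. Separately, the enolate of lactone 33 (LiN(SiMe3)2, THF, −78 °C) would be hydroxylated with 2-(phenylsulfonyl)-3-phenyloxaziridine to 11-hydroxy-13-noreudesm-5-en-12,8β-olide F4. The sodium alkoxide of F4 (NaH, DMF, 60 °C) should open F3 at its CH2 terminus and give ether lactone 36, where the route is rejoined.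

2. Step 27 (alkene isomerisation). The ruthenium hydride may fail to turn over on the trisubstituted ring alkene, or may instead move the isopropenyl alkene or the strained C5=C6 bond of the decalin. The fallback moves the alkene with base before the lactone exists and sets out from 44. KOt-Bu in DMSO at rt, acting on the potassium carboxylate of 44, should isomerise the allyl ether to the enol ether and give (2R)-5-El-2-[8β-(triethylsilyloxy)-11,12,13-trinoreudesm-5-en-7β-yl]-3,4-dihydro-2H-pyran-2-carboxylic acid F5. Bu4NF in THF followed by EDC·HCl and DMAP would then remove the silyl group and close the γ-lactone under non-acidic conditions, arriving directly at target 47.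

3. Step 15 (hydrogenation that sets C4). The kinetic cis-dimethyl configuration may be lost through double-bond migration or equilibration on the palladium surface towards the more stable trans epimer, and the enone alkene may be over-reduced. The fallback replaces surface catalysis by stoichiometric diimide (from 2-nitrobenzenesulfonyl hydrazide and Et3N, CH2Cl2, rt). Diimide transfers both hydrogens in one concerted suprafacial step to the exposed α face of the C3=C4 bond, cannot pass through allyl-metal intermediates and leaves the conjugated C=C alone. It sets out from dienone 24 and returns to octalone 25; no compound outside the list is formed (F0).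

Further compounds
F1 | step 22 | [(2S)-2-El-oxiran-2-yl]methanol | C=C[C@@]1(C)CC[C@H]([C@]2(CO)CO2)C[C@@H]1C(C)=C
F2 | step 22 | (2R)-2-El-oxirane-2-carbaldehyde | C=C[C@@]1(C)CC[C@H]([C@]2(C=O)CO2)C[C@@H]1C(C)=C
F3 | step 22 | (2R)-2-ethenyl-2-El-oxirane | C=C[C@@]1(C)CC[C@H]([C@]2(C=C)CO2)C[C@@H]1C(C)=C
F4 | step 22 | 11-hydroxy-13-noreudesm-5-en-12,8β-olide (C11 epimers) | O=C1O[C@@H]2C[C@@]3(C)CCC[C@H](C)C3=C[C@@H]2C1O
F5 | step 27 | (2R)-5-El-2-[8β-(triethylsilyloxy)-11,12,13-trinoreudesm-5-en-7β-yl]-3,4-dihydro-2H-pyran-2-carboxylic acid | C=C[C@@]1(C)CC[C@H](C2=CO[C@@]([C@H]3C=C4[C@@H](C)CCC[C@]4(C)C[C@H]3O[Si](CC)(CC)CC)(CC2)C(=O)O)C[C@@H]1C(C)=C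
F0 | step 15 | none | none
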